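**Retrosynthetic overview**

1. Target 26 ⇐ diol 25 ⇐ bicyclic keto diester 19. The two acetoxymethyl arms on C4 are the two esters of a malonate; C8=CH2 and the C12–C15 diene come from Wittig reactions on a C8 ketone and a C12 aldehyde.
2. 19 ⇐ open-chain 17 in one flask: ring B first (C5–C6, radical 6-exo closure), then ring A (C3–C4, malonate alkylation). The enabling feature is twofold: C4 of ring A carries two identical one-carbon arms and is bonded to C5, so it can be a non-stereogenic malonate carbon (acceptor at C5, then carbanion toward C3–Cl); and C8 of ring B is a carbonyl-level carbon separated from C5 by C7 and C6, so a C8 cyclopropanol ether (ring CH2 groups = C6 and C7) is a latent C6 radical.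
3. 17 ⇐ ester 11 (Kulinkovich cyclopropanation, alkene cleavage, Knoevenagel condensation); 11 ⇐ allylic ester 7 by Ireland–Claisen rearrangement, which sets C9 and the quaternary C10 by chirality transfer from (S)-but-3-yn-2-ol.
4. Order of ring formation: temporary cyclopropane (opened again in the key step) → ring B → ring A.

Key step: step 10

Remark: carbon atoms are referred to by labdane numbering (C1–C20), and the target is the (5S,9R,10S) enantiomer (ent-labdane series). Metalated forms of numbered compounds and transient species within one mechanistic event are not numbered.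

**Route**

Step 1
Reactants: 1 (S)-but-3-yn-2-ol; 2 1-chloro-3-iodopropane
Product: 3 (2S)-7-chlorohept-3-yn-2-ol
Conditions: n-BuLi (2.1 equiv), THF, −78 → 0 °C; then DMPU, 2, −78 → 25 °C
Reagents that add atoms: none
Why: Alkylation of the lithium acetylide (alkoxide–acetylide dianion) by SN2 displacement of iodide, the far better leaving group of 2, adds C1–C3 and keeps the chloride for the key step; the carbinol stereocentre is not touched.

Step 2
Reactants: 3 (2S)-7-chlorohept-3-yn-2-ol
Product: 4 (2S,3Z)-7-chloro-4-iodohept-3-en-2-ol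
Conditions: NaAlH2(OCH2CH2OCH3)2, THF, 0 → 25 °C; then I2, −78 → 0 °C
Reagents that add atoms: iodine, II
Why: Hydroxyl-directed trans-hydroalumination of the propargylic alcohol puts hydride on the proximal and aluminium on the distal alkyne carbon, and iodinolysis of the C–Al bond with retention should give the Z vinyl iodide (reduction–iodination of a propargylic alcohol); no stereocentre is formed.

Step 3
Reactants: 4 (2S,3Z)-7-chloro-4-iodohept-3-en-2-ol
Product: 5 (2S,3E)-7-chloro-4-methylhept-3-en-2-ol
Conditions: Me2CuLi (from copper iodide CuI and MeLi, 4 equiv), Et2O, −20 → 0 °C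
Reagents that add atoms: lithium dimethylcuprate, [Li+].C[Cu-]C
Why: Gilman cuprate cross-coupling replaces the vinylic iodide by methyl (the future C20) with retention of geometry, so the chloropropyl chain ends trans and the methyl cis to the carbinol carbon (E); the alkyl chloride is inert and excess cuprate covers the free hydroxyl.

Step 4
Reactants: 5 (2S,3E)-7-chloro-4-methylhept-3-en-2-ol; 6 4-(benzyloxy)butanoic acid
Product: 7 (2S,3E)-7-chloro-4-methylhept-3-en-2-yl 4-(benzyloxy)butanoate
Conditions: DCC, DMAP (cat.), CH2Cl2, 0 → 25 °C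
Reagents that add atoms: none
Why: Steglich esterification takes place at the acyl carbon, so the S carbinol centre is carried unchanged into the ester.

Step 5
Reactants: 7 (2S,3E)-7-chloro-4-methylhept-3-en-2-yl 4-(benzyloxy)butanoate
Product: 11 methyl (2S,3R,4E)-2-[2-(benzyloxy)ethyl]-3-(3-chloropropyl)-3-methylhex-4-enoate, via Z-silyl ketene acetal 8 (not isolated), via trimethylsilyl ester 9 (not isolated), via carboxylic acid 10 (not isolated)
Conditions: LDA, THF/DMPU (3:1), −78 °C; Me3SiCl, −78 → 60 °C; then MeOH, 0 °C; Me3SiCHN2, 0 → 25 °C (one flask)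
Reagents that add atoms: (trimethylsilyl)diazomethane, C[Si](C)(C)C=[N+]=[N-]; chlorotrimethylsilane, C[Si](C)(C)Cl (its silicon stays only in 8 and 9)
Why: Ireland–Claisen rearrangement: enolisation in the presence of DMPU should give the ketene acetal with the benzyloxyethyl arm cis to OSiMe3, and the chair transition state with the carbinol methyl equatorial transfers the S carbinol chirality to the quaternary C10 (R) and to C9 (S) while forming the E propenyl group; methanolysis of the silyl ester and methylation of the acid follow in the same flask.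

Step 6
Reactants: 11 methyl (2S,3R,4E)-2-[2-(benzyloxy)ethyl]-3-(3-chloropropyl)-3-methylhex-4-enoate
Product: 12 1-[(3S,4R,5E)-1-(benzyloxy)-4-(3-chloropropyl)-4-methylhept-5-en-3-yl]cyclopropan-1-ol
Conditions: EtMgBr (3 equiv), Ti(OiPr)4 (30 mol%), THF, 0 → 25 °C
Reagents that add atoms: ethylmagnesium bromide, CC[Mg]Br
Why: Kulinkovich cyclopropanation: the titanacyclopropane made from EtMgBr and Ti(OiPr)4 adds twice to the ester carbonyl and gives the C8 cyclopropanol whose ring methylenes are C6 and C7; C8 carries two equivalent ring carbons and is not stereogenic, and the internal alkene, the chloride and the benzyl ether are left alone.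

Step 7
Reactants: 12 1-[(3S,4R,5E)-1-(benzyloxy)-4-(3-chloropropyl)-4-methylhept-5-en-3-yl]cyclopropan-1-ol
Product: 13 {1-[(3S,4R,5E)-1-(benzyloxy)-4-(3-chloropropyl)-4-methylhept-5-en-3-yl]cyclopropoxy}triethylsilane
Conditions: Et3SiOTf, 2,6-lutidine, CH2Cl2, −78 °C
Reagents that add atoms: triethylsilyl trifluoromethanesulfonate, CC[Si](CC)(CC)OS(=O)(=O)C(F)(F)F
Why: Silyl ether formation at the tertiary cyclopropanol prevents hemiacetal and oxa-Michael closure onto C5 in the next two steps and turns the ring into an oxidisable precursor of the β-keto radical.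

Step 8
Reactants: 13 {1-[(3S,4R,5E)-1-(benzyloxy)-4-(3-chloropropyl)-4-methylhept-5-en-3-yl]cyclopropoxy}triethylsilane
Product: 15 (2S,3S)-5-(benzyloxy)-2-(3-chloropropyl)-2-methyl-3-[1-(triethylsilyloxy)cyclopropyl]pentanal, via vicinal diol 14 (not isolated)
Conditions: OsO4 (2 mol%), NaIO4 (4 equiv), 2,6-lutidine, dioxane/H2O (3:1), 25 °C
Reagents that add atoms: sodium periodate, [Na+].[O-]I(=O)(=O)=O (terminal oxidant; the oxygen is delivered through OsO4)
Why: Lemieux–Johnson oxidative cleavage (osmylation to diol 14, then periodate cleavage) of the only alkene removes the two carbons that carried the chirality-transfer centre and unveils C5 as a non-enolisable aldehyde on the quaternary C10.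

Step 9
Reactants: 15 (2S,3S)-5-(benzyloxy)-2-(3-chloropropyl)-2-methyl-3-[1-(triethylsilyloxy)cyclopropyl]pentanal; 16 dimethyl malonate
Product: 17 dimethyl 2-[(2R,3S)-5-(benzyloxy)-2-(3-chloropropyl)-2-methyl-3-[1-(triethylsilyloxy)cyclopropyl]pentylidene]propanedioate
Conditions: piperidine (20 mol%), AcOH (20 mol%), toluene, 4 Å molecular sieves, 80 °C
Reagents that add atoms: none
Why: Knoevenagel condensation of the non-enolisable aldehyde installs C4 with both future C18/C19 arms as an alkylidene malonate; the two esters are identical, so no alkene isomers can arise.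

Step 10
Reactants: 17 dimethyl 2-[(2R,3S)-5-(benzyloxy)-2-(3-chloropropyl)-2-methyl-3-[1-(triethylsilyloxy)cyclopropyl]pentylidene]propanedioate
Product: 19 dimethyl (4aR,5S,8aS)-5-[2-(benzyloxy)ethyl]-4a-methyl-6-oxooctahydronaphthalene-1,1(2H)-dicarboxylate, via monocyclic chloro keto malonate 18 (not isolated)
Conditions: 9-mesityl-10-methylacridinium tetrafluoroborate (5 mol%), 2,6-lutidine (20 mol%), MeCN/MeOH (20:1), 450 nm LEDs, 25 °C; then Cs2CO3 (3 equiv), NaI (20 mol%), 60 °C (same flask)
Reagents that add atoms: none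
Why: Proposed new method: single-electron oxidation of the siloxycyclopropane by the photoexcited acridinium, ring opening of the radical cation with transfer of Et3Si to methanol, and 6-exo-trig addition of the resulting β-keto C6 radical to C5 of the alkylidene malonate close ring B, after which the acridinyl radical reduces the malonyl radical to the C4 malonate anion (radical–polar crossover), which is protonated to 18 and, once Cs2CO3 is added, closes ring A by 6-exo-tet displacement of the C3 chloride, forming the C3–C4 bond. The closest known reaction types are the photoinduced-electron-transfer ring opening of cyclopropyl silyl ethers to β-keto radicals with intramolecular alkene trapping, the Giese cyclisation onto alkylidene malonates, and photoredox radical addition–polar cyclisation cascades that end in an intramolecular alkylation of a stabilised carbanion; joining them into one bicyclisation is the new element. The only new stereocentre, C5, is set in the radical step: in the chair transition state of ring B the C9 side chain and the C1–C3 chain on C10 are equatorial, the small C10 methyl is axial and lies in the plane of the alkylidene malonate (least 1,3-allylic strain), so C5–H should end trans to C10–CH3 with the malonate equatorial and gauche to C1, which is the trans-decalin arrangement; C4 is not stereogenic because its two ester arms are identical. The step needs chemoselective oxidation (the siloxycyclopropane is oxidised at a far lower potential than the benzyl ether or the acceptor), exo regioselectivity (secured by the doubly activated, polarised acceptor and the six-membered transition state) and C- rather than O-alkylation (favoured for the soft caesium malonate in a six-membered exo-tet closure). C9, now alpha to the C8 ketone, is expected to equilibrate under the carbonate to the equatorial configuration that the target needs.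

Step 11
Reactants: 19 dimethyl (4aR,5S,8aS)-5-[2-(benzyloxy)ethyl]-4a-methyl-6-oxooctahydronaphthalene-1,1(2H)-dicarboxylate
Product: 20 dimethyl (4aR,5S,8aS)-5-(2-hydroxyethyl)-4a-methyl-6-oxooctahydronaphthalene-1,1(2H)-dicarboxylate
Conditions: H2 (1 atm), Pd/C (10%), EtOAc, 25 °C
Reagents that add atoms: none
Why: Hydrogenolysis of the benzyl ether frees the C12 hydroxyl at the one stage of the route that contains no alkene; the ketone and the esters are inert under these conditions.

Step 12
Reactants: 20 dimethyl (4aR,5S,8aS)-5-(2-hydroxyethyl)-4a-methyl-6-oxooctahydronaphthalene-1,1(2H)-dicarboxylate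
Product: 21 dimethyl (4aR,5S,8aS)-4a-methyl-6-oxo-5-(2-oxoethyl)octahydronaphthalene-1,1(2H)-dicarboxylate
Conditions: Dess–Martin periodinane, CH2Cl2, 0 → 25 °C
Reagents that add atoms: none
Why: Dess–Martin oxidation gives the C12 aldehyde under neutral conditions, which should avoid aldol closure of the 1,4-keto aldehyde and leave C9 untouched.

Step 13
Reactants: 21 dimethyl (4aR,5S,8aS)-4a-methyl-6-oxo-5-(2-oxoethyl)octahydronaphthalene-1,1(2H)-dicarboxylate
Product: 22 dimethyl (4aR,5S,8aS)-4a-methyl-5-[(2E)-3-methyl-4-oxobut-2-en-1-yl]-6-oxooctahydronaphthalene-1,1(2H)-dicarboxylate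
Conditions: Ph3P=C(CH3)CHO (1.3 equiv), toluene, 90 °C
Reagents that add atoms: 2-(triphenylphosphoranylidene)propanal, CC(C=O)=P(c1ccccc1)(c1ccccc1)c1ccccc1
Why: Wittig olefination with the stabilised ylide reacts only at the aldehyde, not at the hindered C8 ketone, and should give the E trisubstituted enal (C12=C13 with the C16 methyl), as is usual for stabilised ylides.

Step 14
Reactants: 22 dimethyl (4aR,5S,8aS)-4a-methyl-5-[(2E)-3-methyl-4-oxobut-2-en-1-yl]-6-oxooctahydronaphthalene-1,1(2H)-dicarboxylate
Product: 24 dimethyl (4aS,5R,8aS)-4a-methyl-6-methylidene-5-[(2E)-3-methylpenta-2,4-dien-1-yl]octahydronaphthalene-1,1(2H)-dicarboxylate, via keto diene 23 (not isolated)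
Conditions: Ph3PCH3Br (5 equiv), KOtBu (4.8 equiv), THF/toluene, 0 → 80 °C
Reagents that add atoms: methyltriphenylphosphonium bromide, C[P+](c1ccccc1)(c1ccccc1)c1ccccc1.[Br-]
Why: Double Wittig methylenation: the ylide first turns the enal into the terminal diene (23) and on warming the hindered C8 ketone into the exocyclic methylene; C9 is epimerisable under the basic conditions but already holds the equatorial, thermodynamically preferred side chain.

Step 15
Reactants: 24 dimethyl (4aS,5R,8aS)-4a-methyl-6-methylidene-5-[(2E)-3-methylpenta-2,4-dien-1-yl]octahydronaphthalene-1,1(2H)-dicarboxylate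
Product: 25 [(4aS,5R,8aS)-4a-methyl-6-methylidene-5-[(2E)-3-methylpenta-2,4-dien-1-yl]octahydronaphthalene-1,1(2H)-diyl]dimethanol
Conditions: LiAlH4, THF, 0 → 50 °C
Reagents that add atoms: none
Why: Hydride reduction of both neopentyl methyl esters gives the C18/C19 diol and leaves the isolated and the conjugated alkenes untouched.

Step 16
Reactants: 25 [(4aS,5R,8aS)-4a-methyl-6-methylidene-5-[(2E)-3-methylpenta-2,4-dien-1-yl]octahydronaphthalene-1,1(2H)-diyl]dimethanol
Product: 26 [(4aS,5R,8aS)-4a-methyl-6-methylidene-5-[(2E)-3-methylpenta-2,4-dien-1-yl]octahydronaphthalene-1,1(2H)-diyl]bis(methylene) diacetate, i.e. (5S,9R,10S)-labda-8(17),12E,14-triene-18,19-diyl diacetate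
Conditions: Ac2O, pyridine, DMAP (cat.), 25 °C
Reagents that add atoms: acetic anhydride, CC(=O)OC(C)=O
Why: DMAP-catalysed acylation of both primary alcohols gives the diacetate target without touching any stereocentre.

**Compound list**

1 | (S)-but-3-yn-2-ol | C[C@H](O)C#C | starting material
2 | 1-chloro-3-iodopropane | ClCCCI | starting material
3 | (2S)-7-chlorohept-3-yn-2-ol | C[C@H](O)C#CCCCCl | intermediate
4 | (2S,3Z)-7-chloro-4-iodohept-3-en-2-ol | C[C@H](O)/C=C(\I)CCCCl | intermediate
5 | (2S,3E)-7-chloro-4-methylhept-3-en-2-ol | C[C@H](O)/C=C(\C)CCCCl | intermediate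
6 | 4-(benzyloxy)butanoic acid | OC(=O)CCCOCc1ccccc1 | starting material
7 | (2S,3E)-7-chloro-4-methylhept-3-en-2-yl 4-(benzyloxy)butanoate | c1ccccc1COCCCC(=O)O[C@@H](C)/C=C(\C)CCCCl | intermediate
8 | {[(1Z)-4-(benzyloxy)-1-{[(2S,3E)-7-chloro-4-methylhept-3-en-2-yl]oxy}but-1-en-1-yl]oxy}trimethylsilane (Z-silyl ketene acetal, benzyloxyethyl arm cis to OSiMe3) | c1ccccc1COCC/C=C(\O[Si](C)(C)C)O[C@@H](C)/C=C(\C)CCCCl | intermediate
9 | trimethylsilyl (2S,3R,4E)-2-[2-(benzyloxy)ethyl]-3-(3-chloropropyl)-3-methylhex-4-enoate | c1ccccc1COCC[C@H](C(=O)O[Si](C)(C)C)[C@](C)(CCCCl)/C=C/C | intermediate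
10 | (2S,3R,4E)-2-[2-(benzyloxy)ethyl]-3-(3-chloropropyl)-3-methylhex-4-enoic acid | c1ccccc1COCC[C@H](C(O)=O)[C@](C)(CCCCl)/C=C/C | intermediate
11 | methyl (2S,3R,4E)-2-[2-(benzyloxy)ethyl]-3-(3-chloropropyl)-3-methylhex-4-enoate | c1ccccc1COCC[C@H](C(=O)OC)[C@](C)(CCCCl)/C=C/C | intermediate
12 | 1-[(3S,4R,5E)-1-(benzyloxy)-4-(3-chloropropyl)-4-methylhept-5-en-3-yl]cyclopropan-1-ol | c1ccccc1COCC[C@H](C2(O)CC2)[C@](C)(CCCCl)/C=C/C | intermediate
13 | {1-[(3S,4R,5E)-1-(benzyloxy)-4-(3-chloropropyl)-4-methylhept-5-en-3-yl]cyclopropoxy}triethylsilane | c1ccccc1COCC[C@H](C2(O[Si](CC)(CC)CC)CC2)[C@](C)(CCCCl)/C=C/C | intermediate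
14 | (3S,4S)-1-(benzyloxy)-4-(3-chloropropyl)-4-methyl-3-[1-(triethylsilyloxy)cyclopropyl]heptane-5,6-diol (mixture at the two carbinol carbons) | c1ccccc1COCC[C@H](C2(O[Si](CC)(CC)CC)CC2)[C@](C)(CCCCl)C(O)C(C)O | intermediate
15 | (2S,3S)-5-(benzyloxy)-2-(3-chloropropyl)-2-methyl-3-[1-(triethylsilyloxy)cyclopropyl]pentanal | c1ccccc1COCC[C@H](C2(O[Si](CC)(CC)CC)CC2)[C@](C)(CCCCl)C=O | intermediate
16 | dimethyl malonate | COC(=O)CC(=O)OC | starting material
17 | dimethyl 2-[(2R,3S)-5-(benzyloxy)-2-(3-chloropropyl)-2-methyl-3-[1-(triethylsilyloxy)cyclopropyl]pentylidene]propanedioate | c1ccccc1COCC[C@H](C2(O[Si](CC)(CC)CC)CC2)[C@](C)(CCCCl)C=C(C(=O)OC)C(=O)OC | intermediate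
18 | dimethyl 2-[(1R,2R,3S)-3-[2-(benzyloxy)ethyl]-2-(3-chloropropyl)-2-methyl-4-oxocyclohexyl]propanedioate | c1ccccc1COCC[C@@H]2C(=O)CC[C@H](C(C(=O)OC)C(=O)OC)[C@]2(CCCCl)C | intermediate
19 | dimethyl (4aR,5S,8aS)-5-[2-(benzyloxy)ethyl]-4a-methyl-6-oxooctahydronaphthalene-1,1(2H)-dicarboxylate | c1ccccc1COCC[C@@H]2C(=O)CC[C@@H]3C(C(=O)OC)(C(=O)OC)CCC[C@@]23C | intermediate
20 | dimethyl (4aR,5S,8aS)-5-(2-hydroxyethyl)-4a-methyl-6-oxooctahydronaphthalene-1,1(2H)-dicarboxylate | OCC[C@@H]1C(=O)CC[C@@H]2C(C(=O)OC)(C(=O)OC)CCC[C@@]12C | intermediate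
21 | dimethyl (4aR,5S,8aS)-4a-methyl-6-oxo-5-(2-oxoethyl)octahydronaphthalene-1,1(2H)-dicarboxylate | O=CC[C@@H]1C(=O)CC[C@@H]2C(C(=O)OC)(C(=O)OC)CCC[C@@]12C | intermediate
22 | dimethyl (4aR,5S,8aS)-4a-methyl-5-[(2E)-3-methyl-4-oxobut-2-en-1-yl]-6-oxooctahydronaphthalene-1,1(2H)-dicarboxylate | O=C/C(C)=C/C[C@@H]1C(=O)CC[C@@H]2C(C(=O)OC)(C(=O)OC)CCC[C@@]12C | intermediate
23 | dimethyl (4aR,5S,8aS)-4a-methyl-5-[(2E)-3-methylpenta-2,4-dien-1-yl]-6-oxooctahydronaphthalene-1,1(2H)-dicarboxylate | C=C/C(C)=C/C[C@@H]1C(=O)CC[C@@H]2C(C(=O)OC)(C(=O)OC)CCC[C@@]12C | intermediate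
24 | dimethyl (4aS,5R,8aS)-4a-methyl-6-methylidene-5-[(2E)-3-methylpenta-2,4-dien-1-yl]octahydronaphthalene-1,1(2H)-dicarboxylate | C=C/C(C)=C/C[C@@H]1C(=C)CC[C@@H]2C(C(=O)OC)(C(=O)OC)CCC[C@@]12C | intermediate
25 | [(4aS,5R,8aS)-4a-methyl-6-methylidene-5-[(2E)-3-methylpenta-2,4-dien-1-yl]octahydronaphthalene-1,1(2H)-diyl]dimethanol | C=C/C(C)=C/C[C@@H]1C(=C)CC[C@@H]2C(CO)(CO)CCC[C@@]12C | intermediate
26 | [(4aS,5R,8aS)-4a-methyl-6-methylidene-5-[(2E)-3-methylpenta-2,4-dien-1-yl]octahydronaphthalene-1,1(2H)-diyl]bis(methylene) diacetate, (5S,9R,10S)-labda-8(17),12E,14-triene-18,19-diyl diacetate | C=C/C(C)=C/C[C@@H]1C(=C)CC[C@@H]2C(COC(C)=O)(COC(C)=O)CCC[C@@]12C | target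

**Step count and risks**

Total step count: 16. Longest linear sequence: 16 steps (1 → 26).

Steps most likely to fail:

Step 10 (Proposed new method). What may go wrong: slow or unselective photo-oxidation, quenching of the C6 radical before it cyclises, poor facial selectivity in the closure of ring B (it rests on a modest chair preference), or ester cleavage during a slow alkylation. The fallback uses known chemistry, sets out from 17 and comes back at 19; it gives up the photochemical radical–polar crossover and separates the two ring closures. Stoichiometric Fe(NO3)3·9H2O (trivalent iron) with 1,4-cyclohexadiene in DMF opens the cyclopropyl silyl ether to the same β-keto radical, which closes ring B 6-exo onto the alkylidene malonate and is ended by hydrogen-atom transfer; this is the known iron-mediated ring opening–cyclisation of cyclopropyl silyl ethers and would give the monocyclic chloro keto malonate 18 as an isolated compound, whose C5 epimers could be separated at this point. A separate, conventional intramolecular malonate alkylation (Cs2CO3, NaI, DMF, 60 °C) then closes ring A to 19. No compound outside the list is made (F0).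

Step 6. What may go wrong: slow ligand exchange and carbonyl insertion at the hindered, alpha-branched ester, and enolisation of the ester by the Grignard reagent. The fallback sets out from 11 and comes back at 13, bypassing the free cyclopropanol 12. MeNHOMe·HCl with iPrMgCl converts 11 into the Weinreb amide (2S,3R,4E)-2-[2-(benzyloxy)ethyl]-3-(3-chloropropyl)-N-methoxy-N,3-dimethylhex-4-enamide F1. MeMgBr then gives the methyl ketone (3S,4R,5E)-3-[2-(benzyloxy)ethyl]-4-(3-chloropropyl)-4-methylhept-5-en-2-one F2. Kinetic enolisation at the methyl group (LDA, Et3SiCl, THF, −78 °C) gives the silyl enol ether {[(3S,4R,5E)-3-[2-(benzyloxy)ethyl]-4-(3-chloropropyl)-4-methylhepta-1,5-dien-2-yl]oxy}triethylsilane F3. Simmons–Smith cyclopropanation (Et2Zn, CH2I2, CH2Cl2) of the electron-rich enol ether, which should be much faster than that of the hindered propenyl group, gives 13 directly.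

Step 14. What may go wrong: incomplete olefination of the hindered, enolisable C8 ketone and attack of excess ylide on the methyl esters. The fallback sets out from 22 and comes back at 24. One equivalent of Ph3P=CH2 at −78 °C methylenates only the enal, and the keto diene 23 is isolated. Me3SiCH2Li with CeCl3 (THF, −78 °C), a weakly basic organocerium addition that should prefer the ketone to the neopentyl esters, gives the β-hydroxysilane dimethyl (4aR,5S,8aS)-6-hydroxy-4a-methyl-5-[(2E)-3-methylpenta-2,4-dien-1-yl]-6-[(trimethylsilyl)methyl]octahydronaphthalene-1,1(2H)-dicarboxylate F4 as a mixture at the carbinol carbon. Peterson elimination (KH, THF) then gives 24.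

Further compounds
F0 | step 10 | none | none
F1 | step 6 | (2S,3R,4E)-2-[2-(benzyloxy)ethyl]-3-(3-chloropropyl)-N-methoxy-N,3-dimethylhex-4-enamide | c1ccccc1COCC[C@H](C(=O)N(C)OC)[C@](C)(CCCCl)/C=C/C
F2 | step 6 | (3S,4R,5E)-3-[2-(benzyloxy)ethyl]-4-(3-chloropropyl)-4-methylhept-5-en-2-one | c1ccccc1COCC[C@H](C(C)=O)[C@](C)(CCCCl)/C=C/C
F3 | step 6 | {[(3S,4R,5E)-3-[2-(benzyloxy)ethyl]-4-(3-chloropropyl)-4-methylhepta-1,5-dien-2-yl]oxy}triethylsilane | c1ccccc1COCC[C@H](C(=C)O[Si](CC)(CC)CC)[C@](C)(CCCCl)/C=C/C
F4 | step 14 | dimethyl (4aR,5S,8aS)-6-hydroxy-4a-methyl-5-[(2E)-3-methylpenta-2,4-dien-1-yl]-6-[(trimethylsilyl)methyl]octahydronaphthalene-1,1(2H)-dicarboxylate (mixture at the carbinol carbon) | C=C/C(C)=C/C[C@@H]1C(O)(C[Si](C)(C)C)CC[C@@H]2C(C(=O)OC)(C(=O)OC)CCC[C@@]12C
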